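Ring C is closed last at its aryl ketone: the C4–C4a bond is formed by intramolecular Friedel–Crafts acylation of a (2R,3R)-3-aryloxy-2-methoxy-3-arylpropanoic acid that already carries O1, C2, C3 and both stereocentres. The step exploits ring A: C4a lies ortho to O1, ortho to the C5 oxygen and para to the C7 oxygen, and in a 4-benzyloxy-3,5-dimethoxyphenyl ether C4a and C8 are equivalent, so one operation gives the whole chromanone without a regiochemical choice. The C5 methyl ether, peri to the new C4 carbonyl, is then cleaved by chelation together with both benzyl ethers. The acid comes from a trans-glycidate opened with inversion by the ring A phenol.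

Key step: step 8

Remark: the target is read as the (2R,3R)-trans dihydroflavonol 3-methyl ether; locants O1, C2, C3, C4, C4a, C5 to C8 and C8a are those of the chroman-4-one, ring A is the benzo ring, ring B the 2-aryl group and ring C the pyranone; the L-series diacetate Shi ketone is assumed to be at hand (made from L-sorbose).

Step 1
Reactants: 1 3-(benzyloxy)-4-methoxybenzaldehyde
Product: 2 methyl (E)-3-[3-(benzyloxy)-4-methoxyphenyl]prop-2-enoate
Conditions: Ph3P=CHCO2Me, toluene, 80 °C
Reagents that add atoms: methyl (triphenylphosphoranylidene)acetate, COC(=O)C=P(c1ccccc1)(c1ccccc1)c1ccccc1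
Why: Wittig olefination with a stabilised ylide should give the E-enoate, which supplies C2, C3 and C4 of the target.

Step 2
Reactants: 2 methyl (E)-3-[3-(benzyloxy)-4-methoxyphenyl]prop-2-enoate
Product: 3 methyl (2R,3S)-3-[3-(benzyloxy)-4-methoxyphenyl]oxirane-2-carboxylate (trans-glycidate)
Conditions: L-series diacetate Shi ketone (0.3 equiv), KHSO5 (as 2KHSO5·KHSO4·K2SO4), NaHCO3, Bu4NHSO4 (cat.), MeCN/H2O, 0 °C
Reagents that add atoms: potassium peroxymonosulfate, [K+].[O-]S(=O)(=O)OO
Why: Shi asymmetric epoxidation, in which the dioxirane formed from the chiral ketone and KHSO5 should deliver oxygen to one face of the E-enoate through a spiro transition state, the L-series ketone giving the (2R,3S)-trans-glycidate (mirror image of the (2S,3R) product expected from the D-fructose-derived catalyst) and so fixing both stereocentres.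

Step 3
Reactants: 4 4-hydroxy-3,5-dimethoxybenzaldehyde (syringaldehyde)
Product: 5 4-(benzyloxy)-3,5-dimethoxybenzaldehyde
Conditions: BnBr, K2CO3, DMF, rt
Reagents that add atoms: benzyl bromide, BrCc1ccccc1
Why: Williamson etherification of the only phenol should protect the future C6 oxygen as a benzyl ether that leaves in the last step.

Step 4
Reactants: 5 4-(benzyloxy)-3,5-dimethoxybenzaldehyde
Product: 7 4-(benzyloxy)-3,5-dimethoxyphenol, via aryl formate 6 (not isolated)
Conditions: mCPBA, CH2Cl2, rt; then K2CO3 (cat.), MeOH, rt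
Reagents that add atoms: 3-chloroperoxybenzoic acid, OOC(=O)c1cccc(Cl)c1
Why: Baeyer–Villiger (Dakin-type) oxidation, in which the electron-rich aryl group should migrate to oxygen to give the formate, whose methanolysis frees the phenol that becomes O1.

Step 5
Reactants: 3 methyl (2R,3S)-3-[3-(benzyloxy)-4-methoxyphenyl]oxirane-2-carboxylate; 7 4-(benzyloxy)-3,5-dimethoxyphenol
Product: 8 methyl (2R,3R)-3-[4-(benzyloxy)-3,5-dimethoxyphenoxy]-3-[3-(benzyloxy)-4-methoxyphenyl]-2-hydroxypropanoate
Conditions: 7 (1.2 equiv), Cs2CO3 (0.2 equiv), DMF, 45 °C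
Reagents that add atoms: none
Why: Base-catalysed epoxide opening, in which the phenoxide of 7 should attack the benzylic C3 of the glycidate (activated by the aryl group, while C2 next to the ester resists substitution) in an SN2 anti-opening, so that C3 is inverted from S to R and becomes C2 of the target with the ring A ether in place, the C2 hydroxyl keeping its R configuration.

Step 6
Reactants: 8 methyl (2R,3R)-3-[4-(benzyloxy)-3,5-dimethoxyphenoxy]-3-[3-(benzyloxy)-4-methoxyphenyl]-2-hydroxypropanoate
Product: 9 methyl (2R,3R)-3-[4-(benzyloxy)-3,5-dimethoxyphenoxy]-3-[3-(benzyloxy)-4-methoxyphenyl]-2-methoxypropanoate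
Conditions: Ag2O, MeI, 4 Å MS, MeCN, 40 °C, dark
Reagents that add atoms: iodomethane, CI
Why: Purdie methylation of the α-hydroxy ester under non-basic conditions should install the C3 methoxy group without enolisation, so neither epimerisation nor β-elimination of the aryloxide is expected.

Step 7
Reactants: 9 methyl (2R,3R)-3-[4-(benzyloxy)-3,5-dimethoxyphenoxy]-3-[3-(benzyloxy)-4-methoxyphenyl]-2-methoxypropanoate
Product: 10 (2R,3R)-3-[4-(benzyloxy)-3,5-dimethoxyphenoxy]-3-[3-(benzyloxy)-4-methoxyphenyl]-2-methoxypropanoic acid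
Conditions: LiOH·H2O, THF/H2O, 0 °C; then 1 M HCl
Reagents that add atoms: lithium hydroxide, [Li+].[OH-]
Why: Saponification of the activated α-alkoxy ester should be fast at 0 °C, where ester enolisation (and with it E1cB loss of the aryloxide or epimerisation) is slow.

Step 8
Reactants: 10 (2R,3R)-3-[4-(benzyloxy)-3,5-dimethoxyphenoxy]-3-[3-(benzyloxy)-4-methoxyphenyl]-2-methoxypropanoic acid
Product: 12 (2R,3R)-6-(benzyloxy)-2-[3-(benzyloxy)-4-methoxyphenyl]-3,5,7-trimethoxy-2,3-dihydro-4H-chromen-4-one, via mixed trifluoroacetic anhydride 11 (not isolated)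
Conditions: TFAA (3 equiv), CH2Cl2, 0 °C to rt
Reagents that add atoms: trifluoroacetic anhydride (atoms carried only in intermediate 11), O=C(OC(=O)C(F)(F)F)C(F)(F)F
Why: TFAA converts acid 10 into mixed anhydride 11, whose acyl carbon (the future C4) is attacked by the ring A carbon ortho to O1 (the future C4a), and loss of a proton from the arenium ion gives the aryl ketone, an intramolecular Friedel–Crafts acylation of the 3-aryloxypropanoic acid type used for chroman-4-ones. Ring C closes in the 6-exo-trig mode. No stereocentre is formed; C2 and C3 are carried over from steps 2 and 5, and C3, now α to the ketone, already has the thermodynamically preferred trans (diequatorial) arrangement, so acid-promoted enolisation should not erode it. The step needs site selectivity between C4a and C8 and between ring A and ring B: C4a and C8 are interchanged by rotation about the O1–C8a bond, each is activated by three oxygens (ortho O1, ortho and para methoxy), whereas attack by ring B would need a five-membered indanone at a carbon activated by one para oxygen only. The benzylic C2–O1 bond should survive because the C3 methoxy and acyl groups destabilise a C2 cation and TFAA works without a strong Lewis acid.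

Step 9
Reactants: 12 (2R,3R)-6-(benzyloxy)-2-[3-(benzyloxy)-4-methoxyphenyl]-3,5,7-trimethoxy-2,3-dihydro-4H-chromen-4-one
Product: 14 (2R,3R)-5,6-dihydroxy-2-(3-hydroxy-4-methoxyphenyl)-3,7-dimethoxy-2,3-dihydro-4H-chromen-4-one (target), via debenzylated 5-methyl ether 13 (not isolated)
Conditions: BCl3 (8 equiv), pentamethylbenzene (6 equiv), CH2Cl2, −78 to 0 °C; then aq. NaHCO3
Reagents that add atoms: none
Why: BCl3 should first cleave both aryl benzyl ethers at low temperature (pentamethylbenzene traps the benzyl cations) and then, held in a six-membered chelate between the C4 carbonyl and the peri C5 oxygen, cleave only the C5 methyl ether (chelation-directed demethylation), the unchelated C7, C4' and aliphatic C3 methyl ethers being retained.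

Compound list
1 | 3-(benzyloxy)-4-methoxybenzaldehyde | O=Cc1ccc(OC)c(OCc2ccccc2)c1 | starting material
2 | methyl (E)-3-[3-(benzyloxy)-4-methoxyphenyl]prop-2-enoate | COC(=O)/C=C/c1ccc(OC)c(OCc2ccccc2)c1 | intermediate
3 | methyl (2R,3S)-3-[3-(benzyloxy)-4-methoxyphenyl]oxirane-2-carboxylate | COC(=O)[C@@H]1O[C@H]1c1ccc(OC)c(OCc2ccccc2)c1 | intermediate
4 | 4-hydroxy-3,5-dimethoxybenzaldehyde (syringaldehyde) | O=Cc1cc(OC)c(O)c(OC)c1 | starting material
5 | 4-(benzyloxy)-3,5-dimethoxybenzaldehyde | O=Cc1cc(OC)c(OCc2ccccc2)c(OC)c1 | intermediate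
6 | 4-(benzyloxy)-3,5-dimethoxyphenyl formate (not isolated) | O=COc1cc(OC)c(OCc2ccccc2)c(OC)c1 | intermediate
7 | 4-(benzyloxy)-3,5-dimethoxyphenol | Oc1cc(OC)c(OCc2ccccc2)c(OC)c1 | intermediate
8 | methyl (2R,3R)-3-[4-(benzyloxy)-3,5-dimethoxyphenoxy]-3-[3-(benzyloxy)-4-methoxyphenyl]-2-hydroxypropanoate | COC(=O)[C@H](O)[C@H](Oc1cc(OC)c(OCc2ccccc2)c(OC)c1)c1ccc(OC)c(OCc2ccccc2)c1 | intermediate
9 | methyl (2R,3R)-3-[4-(benzyloxy)-3,5-dimethoxyphenoxy]-3-[3-(benzyloxy)-4-methoxyphenyl]-2-methoxypropanoate | COC(=O)[C@H](OC)[C@H](Oc1cc(OC)c(OCc2ccccc2)c(OC)c1)c1ccc(OC)c(OCc2ccccc2)c1 | intermediate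
10 | (2R,3R)-3-[4-(benzyloxy)-3,5-dimethoxyphenoxy]-3-[3-(benzyloxy)-4-methoxyphenyl]-2-methoxypropanoic acid | OC(=O)[C@H](OC)[C@H](Oc1cc(OC)c(OCc2ccccc2)c(OC)c1)c1ccc(OC)c(OCc2ccccc2)c1 | intermediate
11 | (2R,3R)-3-[4-(benzyloxy)-3,5-dimethoxyphenoxy]-3-[3-(benzyloxy)-4-methoxyphenyl]-2-methoxypropanoic trifluoroacetic anhydride (not isolated) | O=C(OC(=O)C(F)(F)F)[C@H](OC)[C@H](Oc1cc(OC)c(OCc2ccccc2)c(OC)c1)c1ccc(OC)c(OCc2ccccc2)c1 | intermediate
12 | (2R,3R)-6-(benzyloxy)-2-[3-(benzyloxy)-4-methoxyphenyl]-3,5,7-trimethoxy-2,3-dihydro-4H-chromen-4-one | COc1ccc([C@H]2Oc3cc(OC)c(OCc4ccccc4)c(OC)c3C(=O)[C@@H]2OC)cc1OCc1ccccc1 | intermediate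
13 | (2R,3R)-6-hydroxy-2-(3-hydroxy-4-methoxyphenyl)-3,5,7-trimethoxy-2,3-dihydro-4H-chromen-4-one (not isolated; present in the flask as its aryl dichloroborates) | COc1ccc([C@H]2Oc3cc(OC)c(O)c(OC)c3C(=O)[C@@H]2OC)cc1O | intermediate
14 | (2R,3R)-5,6-dihydroxy-2-(3-hydroxy-4-methoxyphenyl)-3,7-dimethoxy-2,3-dihydro-4H-chromen-4-one | COc1ccc([C@H]2Oc3cc(OC)c(O)c(O)c3C(=O)[C@@H]2OC)cc1O | target

Total step count: 9. Longest linear sequence: 7 steps (steps 1, 2, 5, 6, 7, 8, 9); steps 3 and 4 form the ring A branch.

Steps most likely to fail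

Step 8. The acidic medium may ionise the benzylic C2–O1 ether (loss of the ring A phenol or epimerisation at C2), or the activated α-methoxy acyl unit may lose carbon monoxide before ring closure. The fallback makes the same bond by an anionic Parham cyclisation and sets out from 10. Coupling with MeNHOMe·HCl (EDC·HCl, HOBt, iPr2NEt, CH2Cl2) should give the Weinreb amide (2R,3R)-3-[4-(benzyloxy)-3,5-dimethoxyphenoxy]-3-[3-(benzyloxy)-4-methoxyphenyl]-N,2-dimethoxy-N-methylpropanamide F1. NBS (1 equiv, MeCN, 0 °C) should then brominate ring A once at a carbon ortho to the ether oxygen, both such carbons being equivalent and the most electron-rich in the molecule, to give the aryl bromide (2R,3R)-3-[4-(benzyloxy)-2-bromo-3,5-dimethoxyphenoxy]-3-[3-(benzyloxy)-4-methoxyphenyl]-N,2-dimethoxy-N-methylpropanamide F2. Bromine–lithium exchange with t-BuLi (2.1 equiv, THF, −78 °C) and attack of the aryllithium on the Weinreb amide within the same molecule should return to the route at 12.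

Step 5. The opening may lose configurational integrity at the benzylic carbon through an ion-pair pathway favoured by the para methoxy group, and ester exchange by the phenoxide or C-alkylation of the electron-rich phenol may compete. The fallback sets both stereocentres by an aldol reaction and forms the ether by Mitsunobu inversion; it sets out from 1 and also bypasses steps 2, 6 and 7. N-Acylation of (R)-4-benzyloxazolidin-2-one with methoxyacetyl chloride (n-BuLi, THF, −78 °C) should give (R)-4-benzyl-3-(methoxyacetyl)oxazolidin-2-one F3. Its Evans syn-aldol reaction with 1 (Bu2BOTf, Et3N, CH2Cl2, −78 to 0 °C) should give (R)-4-benzyl-3-[(2R,3S)-3-[3-(benzyloxy)-4-methoxyphenyl]-3-hydroxy-2-methoxypropanoyl]oxazolidin-2-one F4. Mitsunobu etherification with 7 (PPh3, DIAD, toluene, 0 °C to rt) should invert the carbinol carbon and give (R)-4-benzyl-3-[(2R,3R)-3-[4-(benzyloxy)-3,5-dimethoxyphenoxy]-3-[3-(benzyloxy)-4-methoxyphenyl]-2-methoxypropanoyl]oxazolidin-2-one F5. Removal of the auxiliary (LiOH, H2O2, THF/H2O, 0 °C) should return to the route at 10.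

Step 9. Further methyl ethers (at C3, C7 or C4') may be lost, or the Lewis acid may open ring C and epimerise C2 and C3. The fallback separates the two deprotections and sets out from 12. Mild hydrogenolysis (H2, Pd(OH)2/C, EtOAc, rt, stopped at debenzylation to spare the benzylic C2–O1 bond) should give 13 as an isolated compound. Chelation-controlled cleavage of the C5 methyl ether with MgI2·OEt2 (THF/toluene, 50 °C) should then return to the route at 14. This fallback makes no compound outside the list (F0).

Further compounds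
F1 | step 8 | (2R,3R)-3-[4-(benzyloxy)-3,5-dimethoxyphenoxy]-3-[3-(benzyloxy)-4-methoxyphenyl]-N,2-dimethoxy-N-methylpropanamide | CON(C)C(=O)[C@H](OC)[C@H](Oc1cc(OC)c(OCc2ccccc2)c(OC)c1)c1ccc(OC)c(OCc2ccccc2)c1
F2 | step 8 | (2R,3R)-3-[4-(benzyloxy)-2-bromo-3,5-dimethoxyphenoxy]-3-[3-(benzyloxy)-4-methoxyphenyl]-N,2-dimethoxy-N-methylpropanamide | CON(C)C(=O)[C@H](OC)[C@H](Oc1cc(OC)c(OCc2ccccc2)c(OC)c1Br)c1ccc(OC)c(OCc2ccccc2)c1
F3 | step 5 | (R)-4-benzyl-3-(methoxyacetyl)oxazolidin-2-one | COCC(=O)N1[C@H](Cc2ccccc2)COC1=O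
F4 | step 5 | (R)-4-benzyl-3-[(2R,3S)-3-[3-(benzyloxy)-4-methoxyphenyl]-3-hydroxy-2-methoxypropanoyl]oxazolidin-2-one | O=C(N1[C@H](Cc2ccccc2)COC1=O)[C@H](OC)[C@@H](O)c1ccc(OC)c(OCc2ccccc2)c1
F5 | step 5 | (R)-4-benzyl-3-[(2R,3R)-3-[4-(benzyloxy)-3,5-dimethoxyphenoxy]-3-[3-(benzyloxy)-4-methoxyphenyl]-2-methoxypropanoyl]oxazolidin-2-one | O=C(N1[C@H](Cc2ccccc2)COC1=O)[C@H](OC)[C@H](Oc1cc(OC)c(OCc2ccccc2)c(OC)c1)c1ccc(OC)c(OCc2ccccc2)c1
F0 | step 9 | none | none
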